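Start with the easy bookkeeping: each electrophile that reacts consumes one nucleophile and frees one acid. We assume that this acid, like the fed buffer acid, ends up on free nucleophile. We set the homo dimer aside in this reckoning. Once the feed is over, dividing the rate of nucleophile loss by the rate of electrophile loss then gives 2, and time drops out. So we carry the reserve ratio, nucleophile charged less buffer acid fed, per electrophile charged: 2.00.

| flask | electrophile | nucleophile | buffer base | buffer acid | remark | time |
|---|---|---|---|---|---|---|
| east | 0.050 M | 0.15 M | 0.050 M | 0.050 M (fed, over 2.0 min) | the very flask that is asked about, followed so far |  |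
| south-east | 0.10 M | 0.15 M | 0.050 M | 0.050 M (fed, over 2.0 min) | run made earlier |  |
| flask | 0.050 M | 0.150 M | 0.0500 M | 0.0500 M (fed, over 2.0 min) |  | 8.0 min |

- east (time / min: electrophile / %, product / %): 0.333: 96, 4; 0.667: 87, 7; 1.00: 87, 13; 2.00: 78, 22; 4.00: 66, 33
- south-east (time / min: electrophile / %, product / %): 0.500: 91, 7; 1.33: 84, 15; 2.50: 79, 20; 4.00: 71, 30; 6.00: 67, 33

(readings scatter by 2 percentage points)

1. part of the electrophile that has reacted at 8.0 min
2. pH of the solution at 8.0 min

After the feed, by our reckoning:

free nucleophile per electrophile charged = reserve ratio − 2 × fraction reacted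

The east readings give a fractional rate (a pseudo-first-order constant) of 0.139 min⁻¹ over the first minute. We put the knee at the end of the feed, 2.0 min, where the line gives 0.0780 M free nucleophile, about half the charge. The fractional rate then reads 0.0835 min⁻¹, lower.

On our line, with a reserve ratio of 2.00, free nucleophile stays proportional to electrophile, so the inverse of the fraction left climbs straight, and the curve bends without stalling. The slope, read from the last two east readings with their scatter, is 0.117 min⁻¹:

inverse of fraction left at 8.0 min = 1.52 + 0.117 min⁻¹ × 4.00 min = 1.98

That is our 49.5% reacted. The pH we cannot reckon from these runs.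

The forecast differs from our reckoning: 43% reacted and pH 7.5, citing a harder stall in the south-east run “which points to protonation mattering”.

The flask gives 48.4% reacted and pH 9.33.

    electrophile + nucleophile → acid + product + leaving group (k = 0.0180 L mol⁻¹ s⁻¹)
    protonated nucleophile ⇌ nucleophile + acid, settled at all times (K = 4.00 × 10⁻¹⁰ M)
    buffer acid ⇌ buffer base + acid, settled at all times (K = 3.20 × 10⁻⁹ M)
    2 nucleophile → homo dimer (k = 0.00179 L mol⁻¹ s⁻¹)

At 8.00 min the flask holds 2.06 free nucleophile per electrophile left. The neighbour with 0.26 M nucleophile has a reserve ratio of 4.20 and by then reaches 72.1% reacted. The same line then gives 2.76 free nucleophile per electrophile charged, but the neighbour holds 2.13. Its homo dimer stands at 0.0200 M, against 0.00553 M in the flask, and its buffer acid at 16.7% of its charge. Two nucleophile per homo dimer, less the buffer acid still standing, come to 0.633 per electrophile charged.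

(All runs are calculated for substances that don't exist, and the scatter is random.)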